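**Retrosynthetic overview**
1. The strategy rests on C10, a secondary allylic carbinol held between the quaternary ring-fusion carbon C1 and the endocyclic Z-trisubstituted alkene C8=C9 of the seven-membered ring (C1, C5–C10). Cutting C9–C10 gives a C10 aldehyde on C1 and a (Z)-C9 iodoalkene on the C5 side chain (intramolecular Nozaki–Hiyama–Kishi closure).
2. The cyclisation substrate already carries the vanillate on O6, a free C2 ketone and a free C4 tertiary alcohol, so only the phenol silyl ether is removed after ring closure.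
3. The Z-iodoalkene is made from a C6 methallyl carbinol by silicon-tethered ring-closing metathesis (O6–Si–C9=C8) and iododesilylation. A 3-iodo-2-methylallyl metal is not added to C6, because allyl metals react through the γ-carbon, here the iodine-bearing terminus.
4. C6 comes from Brown methallylation of a C6 aldehyde, and C4 from isopropylcerium addition to a C4 ketone anti to C5. C5 and quaternary C1 come from vinyl-cuprate addition and hydroxymethylation of (R)-4-silyloxy-2-methylcyclopentenone, whose C4 silyloxy group relays the chirality.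
5. Ring order: the five-membered ring (C1–C5) is present from the starting enone; the seven-membered ring is closed in step 20.

Key step: step 20

Remark on numbering: C1 quaternary C–Me, C2 C=O, C3 CH2, C4 C(OH)iPr, C5 ring-fusion CH, C6 CH–O-vanilloyl, C7 CH2, C8 =C(Me), C9 =CH, C10 CHOH; β is the face of the C1 methyl, α the opposite face.
Assumption: the Ipc2B allyl reagents of the (+)-α-pinene series deliver the allyl unit to the Si face of an aldehyde, as they do with simple aldehydes.

**Step 1**
Reactants: 1 (R)-4-(tert-butyldimethylsilyloxy)cyclopent-2-en-1-one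
Product: 2 (R)-4-(tert-butyldimethylsilyloxy)-2-iodocyclopent-2-en-1-one
Conditions: I2, pyridine/CH2Cl2, 0 °C to rt
Reagents that add atoms: iodine, II
Why: α-iodination of the enone (conjugate addition of pyridine, iodination of the enolate, E1cB loss of pyridine) should leave the C4 stereocentre untouched.

**Step 2**
Reactants: 2 (R)-4-(tert-butyldimethylsilyloxy)-2-iodocyclopent-2-en-1-one
Product: 3 (R)-4-(tert-butyldimethylsilyloxy)-2-methylcyclopent-2-en-1-one
Conditions: Me4Sn, Pd2(dba)3 (2.5 mol %), AsPh3, CuI, NMP, 80 °C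
Reagents that add atoms: tetramethyltin, C[Sn](C)(C)C
Why: Stille coupling of the α-iodoenone runs under neutral conditions, which avoids base-induced loss of the γ-silyloxy group.

**Step 3**
Reactants: 3 (R)-4-(tert-butyldimethylsilyloxy)-2-methylcyclopent-2-en-1-one
Product: 4 trans-4-(tert-butyldimethylsilyloxy)-2-methyl-1-(trimethylsilyloxy)-3-vinylcyclopent-1-ene (4α-OTBS and 5β-vinyl in target numbering)
Conditions: CH2=CHMgBr, CuI·2LiCl (10 mol %), TMSCl, THF, −78 °C; Et3N, pentane work-up, no chromatography
Reagents that add atoms: vinylmagnesium bromide, C=C[Mg]Br; chlorotrimethylsilane, C[Si](C)(C)Cl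
Why: copper-catalysed conjugate addition with silyl trapping should place the vinyl group on C5 anti to the C4 silyloxy group, as for 2-alkyl-4-silyloxycyclopentenones, and hold the enolate as the regiodefined silyl enol ether.

**Step 4**
Reactants: 4 trans-4-(tert-butyldimethylsilyloxy)-2-methyl-1-(trimethylsilyloxy)-3-vinylcyclopent-1-ene
Product: 5 2-(hydroxymethyl)-2-methyl-3-vinyl-4-(tert-butyldimethylsilyloxy)cyclopentan-1-one with C1 methyl β, C10H2OH α, C5 vinyl β and C4 OTBS α
Conditions: aq. HCHO (37 %), Yb(OTf)3 (10 mol %), THF, rt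
Reagents that add atoms: formaldehyde, C=O
Why: Mukaiyama aldol hydroxymethylation in water should bring formaldehyde to C1 anti to the neighbouring C5 vinyl group, which sets the quaternary centre without base and so without β-elimination of the silyloxy group.

**Step 5**
Reactants: 5 the β-hydroxy ketone
Product: 6 the 1,3-diol with C2 β-OH (trans to C10H2OH)
Conditions: Me4NBH(OAc)3, MeCN/AcOH, −30 °C
Reagents that add atoms: none
Why: Evans–Saksena hydroxyl-directed reduction should deliver hydride from the boron bound to O10 to the α-face of C2 and give one diol; this centre only masks the ketone and is oxidised again in step 19.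

**Step 6**
Reactants: 6 the 1,3-diol
Product: 7 the O2,O10-acetonide (trans-fused 1,3-dioxane) with 4α-OTBS and 5β-vinyl
Conditions: Me2C(OMe)2, PPTS (cat.), CH2Cl2, rt
Reagents that add atoms: 2,2-dimethoxypropane, COC(C)(C)OC
Why: acid-catalysed transketalisation closes the six-membered acetonide on the only 1,3-diol, and the secondary TBS ether is stable to PPTS.

**Step 7**
Reactants: 7 the acetonide silyl ether
Product: 8 the acetonide with free C4 α-OH
Conditions: TBAF, THF, 0 °C to rt
Reagents that add atoms: none
Why: fluoride desilylation removes the relay silyl group while the acetonide and the alkene are inert.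

**Step 8**
Reactants: 8 the C4 alcohol
Product: 9 the C4 ketone (α-vinyl cyclopentanone, acetonide retained)
Conditions: Dess–Martin periodinane, NaHCO3, CH2Cl2, 0 °C to rt; used directly
Reagents that add atoms: none
Why: buffered Dess–Martin oxidation is neutral enough to keep the α-vinyl ketone from epimerising at C5 or moving its alkene into conjugation.

**Step 9**
Reactants: 9 the C4 ketone
Product: 10 the tertiary alcohol with C4 β-OH and α-isopropyl
Conditions: iPrMgCl, anhydrous CeCl3, THF, −78 °C
Reagents that add atoms: isopropylmagnesium chloride, CC(C)[Mg]Cl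
Why: organocerium 1,2-addition suppresses enolisation and β-hydride reduction, and the reagent should approach C4 from the α-face, anti to the C5 vinyl group and the C1 methyl, which sets the C4 carbinol.

**Step 10**
Reactants: 10 the tertiary alcohol
Product: 11 the C4 triethylsilyl ether
Conditions: TESOTf, 2,6-lutidine, CH2Cl2, −78 to 0 °C
Reagents that add atoms: triethylsilyl trifluoromethanesulfonate, CC[Si](CC)(CC)OS(=O)(=O)C(F)(F)F
Why: silyl triflate silylation of the hindered tertiary alcohol protects it against retro-aldol loss at the β-hydroxy aldehyde stage and against the molybdenum catalyst of step 14.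

**Step 11**
Reactants: 11 the vinyl compound
Product: 12 the C6 aldehyde (formyl group β on C5)
Conditions: OsO4 (2 mol %), NaIO4, 2,6-lutidine, dioxane/H2O 3:1, rt
Reagents that add atoms: sodium periodate (terminal oxidant, through catalytic OsO4), [Na+].[O-]I(=O)(=O)=O
Why: Lemieux–Johnson cleavage of the monosubstituted alkene runs under buffered, near-neutral conditions that should not epimerise C5 or eliminate the β-silyloxy group.

**Step 12**
Reactants: 12 the C6 aldehyde
Product: 14 the (6S)-homoallylic alcohol carrying CH2C(CH3)=CH2 on C6, via borinate ester 13 (not isolated)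
Conditions: (−)-Ipc2BOMe, 2-methylallylmagnesium chloride, Et2O, −78 °C to rt; 12, −78 °C; then NaOH, H2O2
Reagents that add atoms: B-(2-methylallyl)diisopinocampheylborane made in the flask, CC(=C)CB([C@@H]1C[C@@H]2C[C@H]([C@H]1C)C2(C)C)[C@@H]1C[C@@H]2C[C@H]([C@H]1C)C2(C)C
Why: Brown methallylboration through a chair transition state should deliver the symmetrical 2-methylallyl group to the Si face of the aldehyde under reagent control, setting C6 as S and avoiding the γ-attack problem of an iodoallyl nucleophile.

**Step 13**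
Reactants: 14 the (6S)-homoallylic alcohol
Product: 15 the O6 dimethyl(vinyl)silyl ether
Conditions: CH2=CHSiMe2Cl, imidazole, DMAP (cat.), CH2Cl2, 0 °C to rt
Reagents that add atoms: chloro(dimethyl)vinylsilane, C=C[Si](C)(C)Cl
Why: silylation of the secondary alcohol installs the temporary silicon tether that carries the future C9.

**Step 14**
Reactants: 15 the vinylsilyl ether
Product: 16 the cyclic alkenylsiloxane (1-oxa-2-silacyclohex-3-ene: O6–SiMe2–C9H=C8(CH3)–C7H2–C6)
Conditions: Mo(=CHCMe2Ph)(=N-2,6-iPr2C6H3)[OCMe(CF3)2]2 (10 mol %), benzene, 25 to 60 °C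
Reagents that add atoms: none
Why: silicon-tethered ring-closing metathesis of a vinylsilyl ether with the molybdenum alkylidene forms C8=C9 inside a six-membered ring, so that C7 and silicon are forced cis.

**Step 15**
Reactants: 16 the cyclic alkenylsiloxane
Product: 18 the (6S,8Z)-iodoalkenyl alcohol with side chain CH(OH)CH2C(CH3)=CHI, via ring-opened silyl ether 17 (not isolated)
Conditions: NIS, 2,6-lutidine, (CF3)2CHOH, 0 °C; aq. NaHCO3/Na2S2O3
Reagents that add atoms: N-iodosuccinimide, O=C1CCC(=O)N1I
Why: iododesilylation is an ipso substitution at C9 through the tertiary β-silyl cation at C8 and should proceed with retention, so iodine takes the place of silicon cis to C7, and the silyl ether left on O6 hydrolyses on work-up.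

**Step 16**
Reactants: 19 vanillic acid
Product: 21 3-methoxy-4-(triisopropylsilyloxy)benzoic acid, via silyl ester 20 (not isolated)
Conditions: TIPSCl (2.3 equiv), imidazole, DMF, rt; then AcOH/THF/H2O, 40 °C
Reagents that add atoms: chlorotriisopropylsilane, CC(C)[Si](Cl)(C(C)C)C(C)C
Why: silylation of both acidic groups followed by selective hydrolysis of the much more labile silyl ester leaves the phenol protected as an acid-stable, fluoride-labile ether.

**Step 17**
Reactants: 18 the (6S,8Z)-iodoalkenyl alcohol; 21 3-methoxy-4-(triisopropylsilyloxy)benzoic acid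
Product: 23 the O6 aroyl ester (O-TIPS vanillate), via mixed anhydride 22 (not isolated)
Conditions: 21, 2,4,6-trichlorobenzoyl chloride, Et3N, THF, rt; then 18, DMAP, toluene, 60 °C
Reagents that add atoms: none
Why: Yamaguchi esterification acylates the hindered secondary C6 alcohol, the only free hydroxyl group, so the ester is in place before C10 and C2 are unmasked.

**Step 18**
Reactants: 23 the O6 aroyl ester
Product: 24 the triol ester with free C2 β-OH, C10H2OH and C4 β-OH
Conditions: TsOH·H2O (0.2 equiv), MeOH/H2O 10:1, rt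
Reagents that add atoms: none
Why: acid-catalysed hydrolysis removes the acetonide and the triethylsilyl ether together, while the aryl silyl ether, the aryl ester and the iodoalkene should be stable to dilute acid.

**Step 19**
Reactants: 24 the triol ester
Product: 25 the keto aldehyde with C10 formyl α on quaternary C1, C2 ketone, C4 β-OH and the (6S,8Z) side chain CH(OCOAr)CH2C(CH3)=CHI on C5
Conditions: Dess–Martin periodinane (3 equiv), NaHCO3, CH2Cl2, 0 °C to rt; crude product used at once
Reagents that add atoms: none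
Why: double Dess–Martin oxidation converts the primary C10 and secondary C2 alcohols while the tertiary C4 alcohol cannot react, and the 1,3-dicarbonyl product cannot enolise at quaternary C1.

**Step 20**
Reactants: 25 the keto aldehyde
Product: 27 the trans-hydroazulene with 10α-OH (10R), C8=C9 alkene, C2 ketone, C4 β-OH and O6 O-TIPS-vanillate, via alkenylchromium 26 (not isolated)
Conditions: CrCl2 (8 equiv), NiCl2 (1 mol % of Cr), degassed DMSO, rt, 0.003 M, slow addition of 25
Reagents that add atoms: none
Why: Nickel(0), formed from NiCl2 and CrCl2, inserts into the C9–I bond with retention and passes the alkenyl group to chromium(III), and the C9 alkenylchromium 26 adds to the C10 aldehyde through a chromium-bridged four-centre transition state. The closest known reaction type is the intramolecular Nozaki–Hiyama–Kishi alkenylation of aldehydes used for medium and large carbocycles. The seven-membered ring (C1, C5–C10) closes by 7-exo-trig addition to the carbonyl group and is trans-fused, because C10 (α on C1) and C6 (β on C5) are trans on the cyclopentane. C10 is set under substrate control: in the chair-like cycloheptene transition state C9 must approach anti to the C1–C2 bond, and the chromium-bound oxygen is expected to take the open sector anti to the axial C1 methyl instead of the sector between that methyl and C2, which gives the 10α alcohol. The step needs chemoselectivity for the aldehyde over the C2 ketone and the aryl ester, which the low basicity and aldehyde preference of organochromium(III) reagents should provide. The Z geometry is fixed in the iodide and carried through with retention, and high dilution with slow addition holds back intermolecular coupling.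

**Step 21**
Reactants: 27 the silyl-protected hydroazulene
Product: 28 the target, (1S,4R,5S,6S,10R)-4,10-dihydroxy-4-isopropyl-1,8-dimethyl-2-oxo-daucan-8-en-6-yl 4-hydroxy-3-methoxybenzoate (CNP0233071.1)
Conditions: TBAF, AcOH (1:1), THF, 0 °C
Reagents that add atoms: none
Why: buffered fluoride cleaves the aryl silyl ether under near-neutral conditions that should not trigger retro-aldol opening of the β-hydroxy ketone or acyl migration.

**Compound list**
1 | (R)-4-(tert-butyldimethylsilyloxy)cyclopent-2-en-1-one | O=C1C=C[C@H](O[Si](C)(C)C(C)(C)C)C1 | starting material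
2 | (R)-4-(tert-butyldimethylsilyloxy)-2-iodocyclopent-2-en-1-one | O=C1C(I)=C[C@H](O[Si](C)(C)C(C)(C)C)C1 | intermediate
3 | (R)-4-(tert-butyldimethylsilyloxy)-2-methylcyclopent-2-en-1-one | O=C1C(C)=C[C@H](O[Si](C)(C)C(C)(C)C)C1 | intermediate
4 | trans-4-(tert-butyldimethylsilyloxy)-2-methyl-1-(trimethylsilyloxy)-3-vinylcyclopent-1-ene | C=C[C@@H]1C(C)=C(O[Si](C)(C)C)C[C@H]1O[Si](C)(C)C(C)(C)C | intermediate
5 | β-hydroxy ketone: C1 methyl β, C10H2OH α, C5 vinyl β, C4 OTBS α, C2 ketone | OC[C@@]1(C)C(=O)C[C@@H](O[Si](C)(C)C(C)(C)C)[C@@H]1C=C | intermediate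
6 | 1,3-diol: as 5 with C2 β-OH | OC[C@@]1(C)[C@H](O)C[C@@H](O[Si](C)(C)C(C)(C)C)[C@@H]1C=C | intermediate
7 | O2,O10-acetonide of 6 | CC1(C)OC[C@@]2(C)[C@H](O1)C[C@@H](O[Si](C)(C)C(C)(C)C)[C@@H]2C=C | intermediate
8 | acetonide with free C4 α-OH | CC1(C)OC[C@@]2(C)[C@H](O1)C[C@@H](O)[C@@H]2C=C | intermediate
9 | acetonide C4 ketone with 5β-vinyl | CC1(C)OC[C@@]2(C)[C@H](O1)CC(=O)[C@@H]2C=C | intermediate
10 | tertiary alcohol: C4 β-OH, α-isopropyl | CC1(C)OC[C@@]2(C)[C@H](O1)C[C@@](O)(C(C)C)[C@@H]2C=C | intermediate
11 | C4 triethylsilyl ether of 10 | CC1(C)OC[C@@]2(C)[C@H](O1)C[C@@](O[Si](CC)(CC)CC)(C(C)C)[C@@H]2C=C | intermediate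
12 | C6 aldehyde (formyl β on C5) | CC1(C)OC[C@@]2(C)[C@H](O1)C[C@@](O[Si](CC)(CC)CC)(C(C)C)[C@@H]2C=O | intermediate
13 | O6 diisopinocampheylborinate of 14 (not isolated) | CC1(C)OC[C@@]2(C)[C@H](O1)C[C@@](O[Si](CC)(CC)CC)(C(C)C)[C@@H]2[C@@H](OB([C@@H]3C[C@@H]4C[C@H]([C@H]3C)C4(C)C)[C@@H]3C[C@@H]4C[C@H]([C@H]3C)C4(C)C)CC(C)=C | intermediate
14 | (6S)-homoallylic alcohol with CH2C(CH3)=CH2 on C6 | CC1(C)OC[C@@]2(C)[C@H](O1)C[C@@](O[Si](CC)(CC)CC)(C(C)C)[C@@H]2[C@@H](O)CC(C)=C | intermediate
15 | O6 dimethyl(vinyl)silyl ether of 14 | CC1(C)OC[C@@]2(C)[C@H](O1)C[C@@](O[Si](CC)(CC)CC)(C(C)C)[C@@H]2[C@@H](O[Si](C)(C)C=C)CC(C)=C | intermediate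
16 | cyclic alkenylsiloxane (O6–SiMe2–C9H=C8(CH3)–C7H2–C6 ring) | CC1(C)OC[C@@]2(C)[C@H](O1)C[C@@](O[Si](CC)(CC)CC)(C(C)C)[C@@H]2[C@@H]3CC(C)=C[Si](C)(C)O3 | intermediate
17 | ring-opened O6 (hexafluoroisopropoxy)dimethylsilyl ether of the (Z)-iodoalkene (not isolated) | CC1(C)OC[C@@]2(C)[C@H](O1)C[C@@](O[Si](CC)(CC)CC)(C(C)C)[C@@H]2[C@@H](O[Si](C)(C)OC(C(F)(F)F)C(F)(F)F)C/C(C)=C\I | intermediate
18 | (6S,8Z)-iodoalkenyl alcohol | CC1(C)OC[C@@]2(C)[C@H](O1)C[C@@](O[Si](CC)(CC)CC)(C(C)C)[C@@H]2[C@@H](O)C/C(C)=C\I | intermediate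
19 | vanillic acid | COc1cc(C(=O)O)ccc1O | starting material
20 | triisopropylsilyl 3-methoxy-4-(triisopropylsilyloxy)benzoate (not isolated) | COc1cc(C(=O)O[Si](C(C)C)(C(C)C)C(C)C)ccc1O[Si](C(C)C)(C(C)C)C(C)C | intermediate
21 | 3-methoxy-4-(triisopropylsilyloxy)benzoic acid | COc1cc(C(=O)O)ccc1O[Si](C(C)C)(C(C)C)C(C)C | intermediate
22 | mixed anhydride of 21 with 2,4,6-trichlorobenzoic acid (not isolated) | COc1cc(C(=O)OC(=O)c2c(Cl)cc(Cl)cc2Cl)ccc1O[Si](C(C)C)(C(C)C)C(C)C | intermediate
23 | O6 aroyl ester of 18 (acetonide and C4 OTES retained) | CC1(C)OC[C@@]2(C)[C@H](O1)C[C@@](O[Si](CC)(CC)CC)(C(C)C)[C@@H]2[C@@H](OC(=O)c3ccc(O[Si](C(C)C)(C(C)C)C(C)C)c(OC)c3)C/C(C)=C\I | intermediate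
24 | triol ester: C2 β-OH, C10H2OH, C4 β-OH | OC[C@@]1(C)[C@H](O)C[C@@](O)(C(C)C)[C@@H]1[C@@H](OC(=O)c2ccc(O[Si](C(C)C)(C(C)C)C(C)C)c(OC)c2)C/C(C)=C\I | intermediate
25 | keto aldehyde, substrate of the key step | O=C[C@@]1(C)C(=O)C[C@@](O)(C(C)C)[C@@H]1[C@@H](OC(=O)c2ccc(O[Si](C(C)C)(C(C)C)C(C)C)c(OC)c2)C/C(C)=C\I | intermediate
26 | C9 alkenylchromium(III) dichloride from 25 (not isolated) | O=C[C@@]1(C)C(=O)C[C@@](O)(C(C)C)[C@@H]1[C@@H](OC(=O)c2ccc(O[Si](C(C)C)(C(C)C)C(C)C)c(OC)c2)C/C(C)=C\[Cr](Cl)Cl | intermediate
27 | trans-hydroazulene, 10α-OH, phenol as TIPS ether | COc1cc(C(=O)O[C@H]2CC(C)=C[C@@H](O)[C@@]3(C)C(=O)C[C@@](O)(C(C)C)[C@H]23)ccc1O[Si](C(C)C)(C(C)C)C(C)C | intermediate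
28 | CNP0233071.1 | COc1cc(C(=O)O[C@H]2CC(C)=C[C@@H](O)[C@@]3(C)C(=O)C[C@@](O)(C(C)C)[C@H]23)ccc1O | target

**Step count and risks**
Total step count: 21. Longest linear sequence: 20 steps (steps 1–15 and 17–21, from compound 1); step 16 is a one-step side branch from vanillic acid.

Steps most likely to fail:

1. Step 20 (Nozaki–Hiyama–Kishi closure). The ring closure may be slower than reduction or dimerisation of the alkenyl metal, the non-enolisable β-keto aldehyde may lose its formyl group, or the facial selectivity at C10 may be poor. The fallback forms the ring at C8=C9 by metathesis instead. It sets out from 14: Yamaguchi esterification with 21 should give the methallyl ester F1; TsOH in MeOH/H2O then frees the triol F2; Dess–Martin oxidation gives the methallyl keto aldehyde F3; vinylmagnesium bromide in THF at −78 °C should add only to the aldehyde and give the divinyl carbinol F4; the Grubbs second-generation catalyst in CH2Cl2 at 40 °C then closes the cycloheptene and the route is rejoined at 27.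

2. Step 14 (silicon-tethered metathesis). The molybdenum catalyst may be deactivated by the crowded, oxygen-rich substrate, or turnover to the trisubstituted alkene may stall. The fallback uses a boron tether with a ruthenium catalyst. It sets out from 14: transesterification with dibutyl vinylboronate should give the mixed vinylboronate F5; the Grubbs second-generation catalyst closes it to the cyclic alkenylboronate F6; iododeboronation with NaOH and I2, which goes with retention, rejoins the route at 18.

3. Step 12 (methallylboration). The bulky reagent may add slowly to the doubly neopentyl aldehyde, or reagent control may not override the substrate's own facial bias. The fallback sets C6 by reduction. It sets out from 12: 2-methylallylmagnesium chloride in THF at −78 °C gives 14 together with the C6 epimer F7; Dess–Martin oxidation of the mixture gives the C6 ketone F8; (R)-Me-CBS/BH3·SMe2 reduction, with ring carbon C5 as the large group, should return 14.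

**Further compounds**
F1 | step 20 | O6 aroyl ester of 14 (methallyl side chain, acetonide and C4 OTES retained) | CC1(C)OC[C@@]2(C)[C@H](O1)C[C@@](O[Si](CC)(CC)CC)(C(C)C)[C@@H]2[C@@H](OC(=O)c3ccc(O[Si](C(C)C)(C(C)C)C(C)C)c(OC)c3)CC(C)=C
F2 | step 20 | methallyl triol ester | OC[C@@]1(C)[C@H](O)C[C@@](O)(C(C)C)[C@@H]1[C@@H](OC(=O)c2ccc(O[Si](C(C)C)(C(C)C)C(C)C)c(OC)c2)CC(C)=C
F3 | step 20 | methallyl keto aldehyde | O=C[C@@]1(C)C(=O)C[C@@](O)(C(C)C)[C@@H]1[C@@H](OC(=O)c2ccc(O[Si](C(C)C)(C(C)C)C(C)C)c(OC)c2)CC(C)=C
F4 | step 20 | divinyl carbinol (C10 vinyl carbinol, 10R) | C=C[C@@H](O)[C@@]1(C)C(=O)C[C@@](O)(C(C)C)[C@@H]1[C@@H](OC(=O)c2ccc(O[Si](C(C)C)(C(C)C)C(C)C)c(OC)c2)CC(C)=C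
F5 | step 14 | O6 butoxy(vinyl)boronate of 14 | CC1(C)OC[C@@]2(C)[C@H](O1)C[C@@](O[Si](CC)(CC)CC)(C(C)C)[C@@H]2[C@@H](OB(OCCCC)C=C)CC(C)=C
F6 | step 14 | cyclic alkenylboronate (O6–B(OBu)–C9H=C8(CH3)–C7H2–C6 ring) | CC1(C)OC[C@@]2(C)[C@H](O1)C[C@@](O[Si](CC)(CC)CC)(C(C)C)[C@@H]2[C@@H]3CC(C)=CB(OCCCC)O3
F7 | step 12 | (6R)-epimer of 14 | CC1(C)OC[C@@]2(C)[C@H](O1)C[C@@](O[Si](CC)(CC)CC)(C(C)C)[C@@H]2[C@H](O)CC(C)=C
F8 | step 12 | C6 ketone | CC1(C)OC[C@@]2(C)[C@H](O1)C[C@@](O[Si](CC)(CC)CC)(C(C)C)[C@@H]2C(=O)CC(C)=C
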